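When I laid the last readings, at 27 h, side by side, I wanted one number per run that I could carry to the gamma flask.

| flask | starting material | partner | time |
|---|---|---|---|
| alpha | 150 mM | 225 mM |  |
| zeta | 75.0 mM | 150 mM |  |
| epsilon | 220 mM | 225 mM |  |
| gamma | 50.0 mM | 450 mM | 27 h |

| run | time / h | [product] / mM |
|---|---|---|
| alpha run | 3.4 | 12.0 |
| alpha run | 6.8 | 23.7 |
| alpha run | 10 | 42.9 |
| alpha run | 14 | 58.3 |
| alpha run | 17 | 67.0 |
| alpha run | 20 | 82.4 |
| alpha run | 24 | 93.4 |
| alpha run | 27 | 105.4 |
| zeta run | 3.4 | 5.9 |
| zeta run | 6.8 | 9.6 |
| zeta run | 10 | 10.7 |
| zeta run | 14 | 16.3 |
| zeta run | 17 | 18.6 |
| zeta run | 20 | 25.6 |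
| zeta run | 24 | 26.9 |
| zeta run | 27 | 32.8 |
| epsilon run | 3.4 | 18.9 |
| epsilon run | 6.8 | 40.7 |
| epsilon run | 10 | 63.7 |
| epsilon run | 14 | 92.7 |
| epsilon run | 17 | 110.7 |
| epsilon run | 20 | 129.2 |
| epsilon run | 24 | 144.4 |
| epsilon run | 27 | 159.0 |

(standard deviation of a reading: 2 mM)

- Overall: starting material + partner -> product.
- Constant volume, constant temperature.
- Bound and free are read together.
- "The second partner" is partner.
- An order is taken over about fifteen percent of the charge, up and down.

- reaction order in [starting material] at the outset, round the charge of the alpha run, defined at two percent of the starting material turned into product (one fixed amount of product, the same in the runs compared)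
- reaction order in [partner] at the outset, round the charge of the alpha run, defined at two percent of the starting material turned into product
- the zeta run starts with 75.0 mM less of starting material and of partner than the alpha run, and with no product. Compared where both hold the same amount of starting material, once fifteen percent of what the zeta run was charged with has turned into product, is the zeta run faster, slower or alike (within a tenth)?
- product in the gamma run at 27 h, as a share of the starting material charged
- which of these the readings show (the product decays / the second partner is lost in pairs / the product binds the second partner / the product speeds the reaction / the substrate pairs with itself / nothing beyond the main steps)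

I began with the main step alone, one starting material plus one partner, and asked what steady constant carries a run from its charge to its last reading. That constant replaces the changing curve by its mean. For the zeta run it came to 0.162 L mol⁻¹ h⁻¹, and I call it the mean constant. Applied to the gamma run, where starting material is the limiting reagent, it gave 84.3%.

The main step alone should give every run one value. But the alpha run gave 0.287 L mol⁻¹ h⁻¹ and the epsilon run 0.417 L mol⁻¹ h⁻¹, both higher than the zeta run, and they rose in the order of the product made.

So I added a speeding by product, with a straight line through the zeta and epsilon values against mean product, taken as half of the last reading. For the gamma run, with a mean product of 21.1 mM, the line gave 0.181 L mol⁻¹ h⁻¹, which lifted the share to 87.2%, higher than before.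

The rest was the error of the method. The line put the alpha run at 0.309 L mol⁻¹ h⁻¹, above its reading. Taking that miss off the gamma constant gave 83.7%. I committed to 87.2%, with that as my lower edge.

The forecast gave orders of 1 in starting material and 1 in partner, the zeta run slower at matched amounts, "the product speeds the reaction", and 87% for the gamma run, which it stepped through by hand. Its ground was this: “So the product speeds the reaction, and zeta is slower at matched amounts.”

The flask gave orders of 1.0 in starting material and 1.1 in partner, the zeta run slower at matched amounts, "the product speeds the reaction", and 83.4% for the gamma run, under my lower edge.

    2 partner ⇌ reagent dimer, settled at all times (37.70 L mol⁻¹)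
    starting material + reagent dimer → product + partner (0.2567 L mol⁻¹ h⁻¹)
    starting material + partner + product → 2 product (12.13 L² mol⁻² h⁻¹)

Where both held the same amount of starting material, the zeta run went at 0.35 of the rate of the alpha run. From its share, the gamma run has a mean constant of 0.157 L mol⁻¹ h⁻¹, lower than the 0.181 L mol⁻¹ h⁻¹ I reckoned. The zeta mean constant puts product at half of the starting material charged in that run at 33.3 h, and the zeta flask took 34.2 h.

All runs stem from a simulated flask on assumed constants, noise included.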